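The ratio of electrophile left to electrophile charged stood at 68.1% in Thursday's run and 68.0% in Tuesday's at 15.0 min, although Tuesday's held 2.69 times the free base, so over that range you can leave the free base out of your reckoning.

common to all: electrophile 0.010 M

| charge | nucleophile | free base | remark | time |
|---|---|---|---|---|
| Thursday's | 0.013 M | 0.013 M | run made earlier |  |
| Tuesday's | 0.013 M | 0.035 M | run made earlier |  |
| red | 0.0130 M | 0.0110 M |  | 30 min |
| teal | 0.0130 M | 0.0220 M |  | 30 min |

- Thursday's (time / min: electrophile / %, product / %): 2.50: 94.2, 7.6; 5.00: 85.3, 12.4; 8.00: 79.5, 20.1; 10.0: 75.7, 24.1; 12.0: 71.2, 26.4; 15.0: 68.1, 31.5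
- Tuesday's (time / min: electrophile / %, product / %): 1.33: 96.0, 2.7; 2.00: 95.1, 3.4; 3.00: 92.0, 9.6; 5.00: 86.8, 14.3; 10.0: 75.2, 24.6; 15.0: 68.0, 31.9

(scatter of a reading: 1 percentage point)

- steps thought possible: electrophile + nucleophile -> acid set free + product; nucleophile + acid set free <-> protonated nucleophile; acid set free + free base <-> salt of the base

- part of the electrophile that has reacted at the end, red
- part of the electrophile that has reacted at the end, teal
- what raising the concentration of free base from its lowest to its highest value here does to the part of the electrophile that has reacted (changes below 5 percentage points count as none) (it falls / no change / it rises)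

Fold the givens into one number, N = k·B·t, where t is the time, B the mean nucleophile over that time, and N the natural log of electrophile charged over electrophile left; with B held fixed, the electrophile is pseudo-first-order. The mean ratio 68.0% gives N = 0.385. Counting one nucleophile lost per electrophile, you reckon B at 0.0114 M, and the rate constant reads k = 2.25 M⁻¹ min⁻¹.

Red and teal have the same charges of electrophile and nucleophile, so your reckoning gives them one N. Try a reacted share of 0.5: B is 0.0105 M, N is 0.709, and the share comes to 50.8%, close to the trial.

Was one number enough? The second-order curve through the same reading, with the nucleophile falling one for one, gives 49.7%, so using the mean costs 1 percentage point, against a scatter of 1 point. The total acid formed at your share, 0.00508 M, is less than red's 0.0110 M of free base. Nucleophile tied up by acid is not counted in B, so any error from that makes your figure high.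

The forecast gives 50% for red and 50% for teal, a little under your 50.8%, and no change, reasoning that “base does not affect the rate”.

The flasks give 46.3% for red and 47.8% for teal, a change of 1.5 points: no change.

    electrophile + nucleophile → acid set free + product (k = 2.40 M⁻¹ min⁻¹)
    nucleophile + acid set free ⇌ protonated nucleophile, settled at all times (K = 14000 M⁻¹)
    acid set free + free base ⇌ salt of the base, settled at all times (K = 10000 M⁻¹)

At 30.0 min red keeps 47% of its nucleophile free. Taking B as the mean of the free nucleophile at start and end, 0.00954 M, your k gives 47.5% for red. In a flask like red with 0.017 M of electrophile, 29% of the nucleophile is free at the end; the same k gives 43.1%, and that flask gives 38.6%.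

The earlier runs and the new flask come from a simulation with constants of no real substance, and the scatter is random.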